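Ring atoms: C1 (=CH2), C2, C3, C4 (CHOH), C5 (CMe2), C6 (CH with the side chain). Removing C6 from the cyclohexane turns the 1,4-related C1/C4 into the 1,3-dicarbonyl pair of 2,2-dimethylcyclopentane-1,3-dione. C6 with its chain is the C22 aldehyde cut from squalene. The key step puts C6 back: in a 1-(1,1-dibromoalkyl)cyclopentanol a β-oxido carbenoid shifts the quaternary C5 from C1 to C6. One operation enlarges cyclopentane to cyclohexanone, forges the hindered C5–C6 bond and leaves the C1=C6 enolate, whose protonation sets C6. It exploits the fully substituted C5 between C4 and C6 as the better migrating carbon.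

Key step: step 7

Assumption: all-E squalene and 2,2-dimethylcyclopentane-1,3-dione are taken as commercial. Epoxide 2 is racemic, which has no consequence because its stereocentres are lost in step 2.

Step 1
Reactants: 1 squalene
Product: 2 rac-6,7-epoxy-6,7-dihydrosqualene (trans epoxide)
Conditions: mCPBA (0.9 equiv), CH2Cl2, 0 °C
Reagents that add atoms: mCPBA, O=C(OO)c1cccc(Cl)c1
Why: Prilezhaev epoxidation with a deficit of peracid should give mono-epoxides; all six trisubstituted alkenes react alike, so 2 forms beside the 2,3- and 10,11-oxides and is carried on within the mono-epoxide fraction, and the two stereocentres set by syn addition to the E-alkene (trans epoxide, racemic) are erased in step 2.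

Step 2
Reactants: 2 rac-6,7-epoxy-6,7-dihydrosqualene
Product: 3 C22 aldehyde (4E,8E,12E)-4,9,13,17-tetramethyloctadeca-4,8,12,16-tetraenal
Conditions: H5IO6, THF–H2O, 0 °C to rt
Reagents that add atoms: none
Why: Periodic acid hydrolyses the epoxide and cleaves the resulting glycol in the same flask (Malaprade cleavage) without attacking the alkenes, and 3 differs by five carbons from the C27 and C17 aldehydes of the isomeric epoxides, so chromatography should separate it.

Step 3
Reactants: 3 C22 aldehyde
Product: 5 C22 gem-dibromide (6E,10E,14E)-18,18-dibromo-2,6,10,15-tetramethyloctadeca-2,6,10,14-tetraene, via TBS hydrazone 4 (not isolated)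
Conditions: (i) TBSNHNHTBS, Sc(OTf)3 (cat.), CH2Cl2, rt, evaporate; (ii) CuBr2, Et3N, MeOH, 0 °C to rt
Reagents that add atoms: copper(II) bromide, Br[Cu]Br; 1,2-bis(tert-butyldimethylsilyl)hydrazine, CC(C)(C)[Si](C)(C)NN[Si](C)(C)C(C)(C)C (atoms of 4 only)
Why: Condensation to the N-silyl hydrazone followed by copper(II)-mediated oxidative bromination (hydrazone to diazoalkane to gem-dibromide with loss of N2) turns CHO into CHBr2 under basic, non-acidic conditions that should spare the four trisubstituted alkenes.

Step 4
Reactants: 6 2,2-dimethylcyclopentane-1,3-dione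
Product: 7 (S)-3-hydroxy-2,2-dimethylcyclopentan-1-one
Conditions: (R)-Me-CBS (20 mol %), BH3·SMe2 (0.6 equiv), THF, −30 °C; MeOH, aqueous work-up
Reagents that add atoms: none
Why: Corey–Bakshi–Shibata reduction desymmetrises the Cs-symmetric dione; the (R)-catalyst binds either carbonyl with the quaternary carbon as the large flank and CH2 as the small flank and delivers hydride to the face that gives the S carbinol (the later C4), and the deficit of borane limits over-reduction.

Step 5
Reactants: 7 (S)-3-hydroxy-2,2-dimethylcyclopentan-1-one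
Product: 8 (S)-3-(tert-butyldimethylsilyloxy)-2,2-dimethylcyclopentan-1-one
Conditions: TBSCl, imidazole, DMF, 40 °C
Reagents that add atoms: TBSCl, CC(C)(C)[Si](C)(C)Cl
Why: Standard silylation protects the secondary alcohol against the organolithium steps, and the β-silyloxy ketone cannot eliminate because the carbon between C=O and C–O is quaternary.

Step 6
Reactants: 5 C22 gem-dibromide; 8 (S)-3-(tert-butyldimethylsilyloxy)-2,2-dimethylcyclopentan-1-one
Product: 10 dibromo carbinol (1R,3S)-3-(tert-butyldimethylsilyloxy)-1-[(4E,8E,12E)-1,1-dibromo-4,9,13,17-tetramethyloctadeca-4,8,12,16-tetraen-1-yl]-2,2-dimethylcyclopentan-1-ol, via dibromoalkyllithium 9 (not isolated)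
Conditions: 5, LDA, THF–Et2O, −105 °C; then 8, −105 to −78 °C; AcOH
Reagents that add atoms: lithium diisopropylamide, [Li]N(C(C)C)C(C)C (lithium of 9 only)
Why: Deprotonation of the gem-dibromide at very low temperature gives the 1,1-dibromoalkyllithium, whose 1,2-addition to the ketone (carbenoid carbonyl addition) joins both halves; attack anti to the silyloxy group should give mainly the drawn C1 epimer, but this centre is destroyed in step 7, so its configuration does not matter.

Step 7
Reactants: 10 dibromo carbinol
Product: 13 (2S,4S)-4-(tert-butyldimethylsilyloxy)-3,3-dimethyl-2-[(3E,7E,11E)-3,8,12,16-tetramethylheptadeca-3,7,11,15-tetraen-1-yl]cyclohexan-1-one, via β-oxido carbenoid 11 (not isolated), via lithium enolate 12 (not isolated)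
Conditions: n-BuLi (2.1 equiv), THF, −95 to 0 °C; then AcOH, THF, −78 °C
Reagents that add atoms: n-butyllithium, [Li]CCCC (lithium of 11 and 12 only)
Why: The first equivalent of n-BuLi deprotonates the carbinol and the second exchanges one bromine to give the β-oxido carbenoid 11; on warming, loss of LiBr from C6 is accompanied by a 1,2-shift of the C1–C5 bond to C6, pushed by the oxido group on C1, so that the cyclopentane C1–C5 becomes the cyclohexane C1–C6 and the lithium enolate 12 (C1=C6) results. The closest known reaction type is the β-oxido carbenoid ring enlargement of cycloalkanone–dibromoalkyllithium adducts, a carbenoid relative of the Tiffeneau–Demjanov and semipinacol rearrangements. No ring is closed by cyclisation: the ring grows by a suprafacial 1,2-alkyl shift, and the same event makes the most hindered bond of the target, C5–C6, intramolecularly. The step needs migration of C5 and not of C2 or of a hydrogen from C7: C5 is the fully substituted, more electron-rich migrating carbon, its shift relieves the strain between the adjacent fully substituted C1 and C5, the lithium-bridged rotamer with C–Br anti to C5 keeps bromine next to the small C2H2 group, and only groups on the oxido-bearing C1 profit from the push of the alkoxide. The new stereocentre C6 is set when 12, an enolate that deprotonation of 13 could not give, is protonated at −78 °C: with the C4 silyloxy group equatorial, the axial C5 methyl group and the silyloxy group shield the same face, so the proton should arrive axially from the opposite face and place the side chain cis to the C4 oxygen (2S,4S in 13), which is also the diequatorial epimer. C4 is not touched.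

Step 8
Reactants: 13 ring-enlarged ketone
Product: 14 achilleol A tert-butyldimethylsilyl ether
Conditions: Cp2TiMe2, toluene, 70 °C
Reagents that add atoms: dimethyltitanocene, [CH3-].[CH3-].[Ti+4].[cH-]1cccc1.[cH-]1cccc1
Why: Petasis methylenation (Cp2Ti=CH2 formed by loss of methane) converts hindered, enolisable ketones into 1,1-disubstituted alkenes under non-basic conditions, so C6 next to the carbonyl should not epimerise, and the trisubstituted alkenes and the silyl ether are inert.

Step 9
Reactants: 14 achilleol A tert-butyldimethylsilyl ether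
Product: 15 achilleol A
Conditions: TBAF, THF, rt to 40 °C
Reagents that add atoms: none
Why: Fluoride-induced desilylation frees the C4 hydroxyl without touching the alkenes or the stereocentres.

Compound list
1 | squalene, (6E,10E,14E,18E)-2,6,10,15,19,23-hexamethyltetracosa-2,6,10,14,18,22-hexaene | CC(C)=CCC/C(C)=C/CC/C(C)=C/CC/C=C(\C)CC/C=C(\C)CCC=C(C)C | starting material
2 | rac-6,7-epoxy-6,7-dihydrosqualene, trans epoxide (one enantiomer drawn) | CC(C)=CCC[C@@]1(C)O[C@@H]1CC/C(C)=C/CC/C=C(\C)CC/C=C(\C)CCC=C(C)C | intermediate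
3 | (4E,8E,12E)-4,9,13,17-tetramethyloctadeca-4,8,12,16-tetraenal | O=CCC/C(C)=C/CC/C=C(\C)CC/C=C(\C)CCC=C(C)C | intermediate
4 | N-(tert-butyldimethylsilyl)hydrazone of 3 (not isolated) | CC(C)(C)[Si](C)(C)NN=CCC/C(C)=C/CC/C=C(\C)CC/C=C(\C)CCC=C(C)C | intermediate
5 | (6E,10E,14E)-18,18-dibromo-2,6,10,15-tetramethyloctadeca-2,6,10,14-tetraene | BrC(Br)CC/C(C)=C/CC/C=C(\C)CC/C=C(\C)CCC=C(C)C | intermediate
6 | 2,2-dimethylcyclopentane-1,3-dione | O=C1CCC(=O)C1(C)C | starting material
7 | (S)-3-hydroxy-2,2-dimethylcyclopentan-1-one | O=C1CC[C@H](O)C1(C)C | intermediate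
8 | (S)-3-(tert-butyldimethylsilyloxy)-2,2-dimethylcyclopentan-1-one | O=C1CC[C@H](O[Si](C)(C)C(C)(C)C)C1(C)C | intermediate
9 | 1,1-dibromoalkyllithium from 5 (not isolated) | [Li]C(Br)(Br)CC/C(C)=C/CC/C=C(\C)CC/C=C(\C)CCC=C(C)C | intermediate
10 | (1R,3S)-3-(tert-butyldimethylsilyloxy)-1-[(4E,8E,12E)-1,1-dibromo-4,9,13,17-tetramethyloctadeca-4,8,12,16-tetraen-1-yl]-2,2-dimethylcyclopentan-1-ol (OH cis to OTBS; the C1 epimer converges) | O[C@]1(C(Br)(Br)CC/C(C)=C/CC/C=C(\C)CC/C=C(\C)CCC=C(C)C)CC[C@H](O[Si](C)(C)C(C)(C)C)C1(C)C | intermediate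
11 | β-oxido carbenoid, lithium alkoxide of the 1-bromo-1-lithioalkyl carbinol (not isolated; carbenoid carbon undefined) | [Li]O[C@]1(C([Li])(Br)CC/C(C)=C/CC/C=C(\C)CC/C=C(\C)CCC=C(C)C)CC[C@H](O[Si](C)(C)C(C)(C)C)C1(C)C | intermediate
12 | lithium enolate (C1=C6) of 13 (not isolated) | [Li]OC1=C(CC/C(C)=C/CC/C=C(\C)CC/C=C(\C)CCC=C(C)C)C(C)(C)[C@@H](O[Si](C)(C)C(C)(C)C)CC1 | intermediate
13 | (2S,4S)-4-(tert-butyldimethylsilyloxy)-3,3-dimethyl-2-[(3E,7E,11E)-3,8,12,16-tetramethylheptadeca-3,7,11,15-tetraen-1-yl]cyclohexan-1-one | O=C1CC[C@H](O[Si](C)(C)C(C)(C)C)C(C)(C)[C@@H]1CC/C(C)=C/CC/C=C(\C)CC/C=C(\C)CCC=C(C)C | intermediate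
14 | tert-butyl{[(1S,3R)-2,2-dimethyl-4-methylidene-3-((3E,7E,11E)-3,8,12,16-tetramethylheptadeca-3,7,11,15-tetraen-1-yl)cyclohexyl]oxy}dimethylsilane | C=C1CC[C@H](O[Si](C)(C)C(C)(C)C)C(C)(C)[C@@H]1CC/C(C)=C/CC/C=C(\C)CC/C=C(\C)CCC=C(C)C | intermediate
15 | achilleol A, (1S,3R)-2,2-dimethyl-4-methylidene-3-[(3E,7E,11E)-3,8,12,16-tetramethylheptadeca-3,7,11,15-tetraen-1-yl]cyclohexan-1-ol | C=C1CC[C@H](O)C(C)(C)[C@@H]1CC/C(C)=C/CC/C=C(\C)CC/C=C(\C)CCC=C(C)C | target

Total step count: 9. Longest linear sequence: 7 (steps 1, 2, 3, 6, 7, 8, 9).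

Steps most likely to fail

**Step 6** is judged the most fragile.
- What may go wrong: the tertiary carbenoid 9 is bulky, basic and short-lived. Enolisation of the neopentyl-type ketone 8, or α-elimination of 9, may outrun the addition.
- The fallback sets out from 5 and 8 and comes back at 13.
- n-BuLi is added at −110 °C to a mixture of 5 and 8. Bromine–lithium exchange gives the smaller, secondary 1-bromoalkyllithium F1, which is trapped at once by 8.
- A cold acetic acid quench gives the bromohydrin F2.
- i-PrMgCl in toluene converts F2 into its chloromagnesium alkoxide F3. On warming, F3 should undergo the halohydrin-type semipinacol ring enlargement with loss of bromide to give 13.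
- F2 is a mixture at the bromine-bearing carbon and this shift is stereospecific. So 13 would be enriched afterwards by base equilibration (DBU) and chromatography.

**Step 7** comes next.
- What may go wrong: C2 or a hydrogen of C7 may migrate in place of C5, or the protonation of 12 may show poor facial selectivity.
- The fallback sets out from 10 and comes back at 13. It runs the shift through a cation in place of a carbenoid.
- AgBF4 with 2,6-di-tert-butylpyridine in CH2Cl2 at low temperature abstracts one bromide from 10. In the resulting α-bromo carbenium ion the intrinsic migratory aptitude of the tertiary alkyl group C5 should dominate, giving the ring-enlarged α-bromo ketone F4.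
- SmI2 in THF–t-BuOH at −78 °C then removes the bromine by way of the samarium enolate F5. This enolate is protonated from the same open face to give 13.

**Step 1** is third.
- What may go wrong: the peracid cannot tell the three kinds of trisubstituted alkene apart, so much of the squalene is diverted into isomeric or multiple epoxidation.
- The fallback replaces 1. It sets out from commercial (2E,6E)-farnesol and pent-4-yn-1-ol and comes back at 3.
- MnO2 oxidation gives (2E,6E)-farnesal F6, and Wittig methylenation gives the tetraene F7.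
- Zirconium-catalysed carboalumination of pent-4-yn-1-ol (Me3Al, Cp2ZrCl2) followed by iodinolysis gives (E)-5-iodo-4-methylpent-4-en-1-ol F8.
- 9-BBN adds to the monosubstituted alkene of F7 to give the B-alkyl borane F9. It is coupled in the same flask with F8 (Suzuki–Miyaura, PdCl2(dppf), K3PO4, DMF–H2O) to give the all-E C22 alcohol F10.
- Parikh–Doering oxidation of F10 gives 3.

Further compounds
F1 | step 6 | 1-bromoalkyllithium from 5 | [Li]C(Br)CC/C(C)=C/CC/C=C(\C)CC/C=C(\C)CCC=C(C)C
F2 | step 6 | bromohydrin, (3S)-1-(1-bromoalkyl)-3-(tert-butyldimethylsilyloxy)-2,2-dimethylcyclopentan-1-ol (mixture at CHBr) | O[C@]1(C(Br)CC/C(C)=C/CC/C=C(\C)CC/C=C(\C)CCC=C(C)C)CC[C@H](O[Si](C)(C)C(C)(C)C)C1(C)C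
F3 | step 6 | chloromagnesium alkoxide of F2 | Cl[Mg]O[C@]1(C(Br)CC/C(C)=C/CC/C=C(\C)CC/C=C(\C)CCC=C(C)C)CC[C@H](O[Si](C)(C)C(C)(C)C)C1(C)C
F4 | step 7 | (4S)-2-bromo-4-(tert-butyldimethylsilyloxy)-3,3-dimethyl-2-[(3E,7E,11E)-3,8,12,16-tetramethylheptadeca-3,7,11,15-tetraen-1-yl]cyclohexan-1-one | O=C1CC[C@H](O[Si](C)(C)C(C)(C)C)C(C)(C)C1(Br)CC/C(C)=C/CC/C=C(\C)CC/C=C(\C)CCC=C(C)C
F5 | step 7 | diiodosamarium(III) enolate of 13 | I[Sm](I)OC1=C(CC/C(C)=C/CC/C=C(\C)CC/C=C(\C)CCC=C(C)C)C(C)(C)[C@@H](O[Si](C)(C)C(C)(C)C)CC1
F6 | step 1 | (2E,6E)-farnesal | CC(C)=CCC/C(C)=C/CC/C(C)=C/C=O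
F7 | step 1 | (3E,7E)-4,8,12-trimethyltrideca-1,3,7,11-tetraene | CC(C)=CCC/C(C)=C/CC/C(C)=C/C=C
F8 | step 1 | (E)-5-iodo-4-methylpent-4-en-1-ol | OCCC/C(C)=C/I
F9 | step 1 | 9-[(3E,7E)-4,8,12-trimethyltrideca-3,7,11-trien-1-yl]-9-borabicyclo[3.3.1]nonane | CC(C)=CCC/C(C)=C/CC/C(C)=C/CCB1C2CCCC1CCC2
F10 | step 1 | (4E,8E,12E)-4,9,13,17-tetramethyloctadeca-4,8,12,16-tetraen-1-ol | OCCC/C(C)=C/CC/C=C(\C)CC/C=C(\C)CCC=C(C)C
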